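## Retrosynthetic overview

1. Ring A (the N-alkyl pyrrolinone) is attached last: its C3–CH2 bond is cut to bromolactam 32 and a terminal alkene (hydroboration, B-alkyl Suzuki–Miyaura coupling). Ring B (the 3-methyltetronic acid) is opened to an O-propanoyl α-hydroxy ester (Dieckmann condensation).
2. Key disconnection: the single bond between the chain CH2 and the CH carbon of the Z-trisubstituted olefin CH=C(CH3)–CH2–C5 (ring B). It is made by a Zweifel olefination (1,2-shift of a primary alkyl group from boron to carbon, then anti-elimination) that joins the western C12 triene iodide 12 and the eastern alkenylboronate 17.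
3. Enabling feature: this olefin has H on the carbon to be alkylated, and CH3 plus the CH2 that leads to C5/O1 of ring B on the other carbon. Its E-alkenylboronate (B cis to CH3) is therefore available by syn-methylboration of a terminal alkyne, and the stereoinvertive rearrangement turns E into the required Z. The two oxygens on C5 and C4 of the future ring B are held in a temporary 1,3-dioxolane ring (cyclic ortho ester) that survives the organolithium and later supplies C2, C3 and the 3-methyl group of ring B.
4. Western fragment: Evans alkylation (methyl stereocentre), Takai olefination, Negishi carboalumination and coupling (E,E-diene). Eastern fragment: (R)-glycidol plus acetylide, ortho ester formation, methylboration.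
5. Ring order: dioxolane (step 9, opened in step 12), furanone ring B (step 15), pyrrolinone ring A (step 16, made apart and joined in step 18).

Key step: step 11

Remark on the chemistry: compounds 1, 2, 8, 13, 15, 27 and 28 are taken as commercially available. The ortho ester carbon of 16, 17, 19, 20 and 21 is an unassigned mixture of epimers that disappears in step 12; ortho esters are purified on base-washed silica.

## Route

Step 1
Reactants: 1 (4R)-4-benzyl-3-propanoyl-1,3-oxazolidin-2-one; 2 tert-butyl bromoacetate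
Product: 4 tert-butyl (3S)-4-[(4R)-4-benzyl-2-oxo-1,3-oxazolidin-3-yl]-3-methyl-4-oxobutanoate, via sodium Z-enolate 3 (not isolated)
Conditions: NaN(SiMe3)2, THF, −78 °C; then 2, −78 to −40 °C
Reagents that add atoms: none
Why: Evans auxiliary alkylation: the chelated Z-sodium enolate 3 is alkylated by the reactive α-bromo ester on the face opposite the C4 benzyl group of the (R)-oxazolidinone, which should set the (3S) methyl-bearing stereocentre.

Step 2
Reactants: 4 tert-butyl (3S)-4-[(4R)-4-benzyl-2-oxo-1,3-oxazolidin-3-yl]-3-methyl-4-oxobutanoate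
Product: 5 tert-butyl (3S)-4-hydroxy-3-methylbutanoate
Conditions: LiBH4, MeOH (1 equiv), THF, 0 °C
Reagents that add atoms: none
Why: Reductive cleavage of the Evans auxiliary: the activated exocyclic imide carbonyl should be reduced to the primary alcohol much faster than the tert-butyl ester, and the stereocentre is not touched.

Step 3
Reactants: 5 tert-butyl (3S)-4-hydroxy-3-methylbutanoate
Product: 6 tert-butyl (3S)-3-methyl-4-oxobutanoate
Conditions: Dess–Martin periodinane, CH2Cl2, 0 °C to rt; used at once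
Reagents that add atoms: none
Why: Dess–Martin oxidation of the primary alcohol under non-basic conditions, so that the α-stereocentre of the aldehyde should be kept.

Step 4
Reactants: 6 tert-butyl (3S)-3-methyl-4-oxobutanoate
Product: 7 tert-butyl (3S,4E)-5-iodo-3-methylpent-4-enoate
Conditions: CrCl2, CHI3, THF/1,4-dioxane, 0 °C to rt
Reagents that add atoms: iodoform, IC(I)I
Why: Takai olefination: the geminal dichromium reagent adds to the aldehyde and eliminates to the E-alkenyl iodide under essentially neutral conditions that should not enolise the α-stereocentre.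

Step 5
Reactants: 8 pent-1-en-4-yne; 7 tert-butyl (3S,4E)-5-iodo-3-methylpent-4-enoate
Product: 10 tert-butyl (3S,4E,6E)-3,7-dimethyldeca-4,6,9-trienoate, via alkenylalane 9 (not isolated)
Conditions: 8, AlMe3, Cp2ZrCl2 (20 mol %), CH2Cl2, 0 °C to rt; then 7, Pd(PPh3)4 (5 mol %), THF, rt
Reagents that add atoms: trimethylaluminium, C[Al](C)C
Why: Zirconium-catalysed Negishi carboalumination (syn addition of CH3–Al across the terminal alkyne, Al on the terminal carbon) fixes the E-trisubstituted olefin, and the palladium-catalysed Negishi-type alkenyl–alkenyl coupling of alane 9 with iodide 7 proceeds with retention at both carbons to give the E,E-diene; the ester and the monosubstituted alkene are inert.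

Step 6
Reactants: 10 tert-butyl (3S,4E,6E)-3,7-dimethyldeca-4,6,9-trienoate
Product: 11 (3S,4E,6E)-3,7-dimethyldeca-4,6,9-trien-1-ol
Conditions: LiAlH4, Et2O, 0 °C
Reagents that add atoms: none
Why: Hydride reduction of the ester to the primary alcohol; isolated and conjugated C=C bonds are inert to LiAlH4 at 0 °C.

Step 7
Reactants: 11 (3S,4E,6E)-3,7-dimethyldeca-4,6,9-trien-1-ol
Product: 12 (4E,6E,8S)-10-iodo-4,8-dimethyldeca-1,4,6-triene
Conditions: I2, PPh3, imidazole, CH2Cl2, 0 °C
Reagents that add atoms: iodine, II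
Why: Appel-type iodination: SN2 displacement of the oxyphosphonium group at the primary carbon by iodide.

Step 8
Reactants: 13 (R)-glycidol
Product: 14 (2S)-pent-4-yne-1,2-diol
Conditions: LiC≡CH·H2NCH2CH2NH2 (2.5 equiv), DMSO, 0 °C to rt; aqueous work-up
Reagents that add atoms: lithium acetylide, [Li]C#C
Why: SN2 opening of the epoxide at its unsubstituted carbon by acetylide (the free hydroxyl is carried as its alkoxide); the stereocentre is not a reacting centre and only its descriptor changes from R to S.

Step 9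
Reactants: 14 (2S)-pent-4-yne-1,2-diol; 15 triethyl orthopropanoate
Product: 16 (4S)-2-ethoxy-2-ethyl-4-(prop-2-yn-1-yl)-1,3-dioxolane
Conditions: pyridinium p-toluenesulfonate (cat.), CH2Cl2, rt; Et3N quench
Reagents that add atoms: none
Why: Acid-catalysed transorthoesterification: the 1,2-diol displaces two ethoxy groups and closes the five-membered cyclic ortho ester, a base-stable temporary ring that also carries the three propanoyl carbons of the future furanone; the new ortho ester carbon forms as an irrelevant mixture of epimers.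

Step 10
Reactants: 16 (4S)-2-ethoxy-2-ethyl-4-(prop-2-yn-1-yl)-1,3-dioxolane
Product: 17 2-{(1E)-3-[(4S)-2-ethoxy-2-ethyl-1,3-dioxolan-4-yl]-2-methylprop-1-en-1-yl}-4,4,5,5-tetramethyl-1,3,2-dioxaborolane
Conditions: bis(pinacolato)diboron, MeI, CuCl (10 mol %), Xantphos (10 mol %), NaOtBu, THF, rt
Reagents that add atoms: bis(pinacolato)diboron, CC1(C)OB(OC1(C)C)B1OC(C)(C)C(C)(C)O1; iodomethane, CI
Why: Copper-catalysed three-component carboboration (methylboration) of a terminal alkyne: syn-borylcupration places boron on the terminal carbon and the alkenylcopper is methylated with retention, so boron and the new methyl group should be cis (E-boronate).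

Step 11
Reactants: 12 (4E,6E,8S)-10-iodo-4,8-dimethyldeca-1,4,6-triene; 17 2-{(1E)-3-[(4S)-2-ethoxy-2-ethyl-1,3-dioxolan-4-yl]-2-methylprop-1-en-1-yl}-4,4,5,5-tetramethyl-1,3,2-dioxaborolane
Product: 21 (4S)-2-ethoxy-2-ethyl-4-[(2Z,6S,7E,9E)-2,6,10-trimethyltrideca-2,7,9,12-tetraen-1-yl]-1,3-dioxolane, via alkyllithium 18 (not isolated), via lithium boronate complex 19 (not isolated), via β-iodoboronic ester 20 (not isolated)
Conditions: 12, t-BuLi (2.0 equiv), Et2O, −78 °C; then 17, THF, −78 °C; then I2 (1.1 equiv), THF, −78 °C; then NaOMe, MeOH, −78 °C to rt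
Reagents that add atoms: none
Why: Zweifel olefination (closest known type: iodine-induced 1,2-metallate rearrangement of an alkenylboronate complex followed by base-induced anti-β-elimination): iodine–lithium exchange on 12 gives the primary alkyllithium 18, which adds to the boron of 17 to give the tetracoordinate boronate 19. Iodine attacks the electron-rich alkenyl–boron π bond of 19 and the primary alkyl group shifts from boron to the adjacent CH carbon anti to the iodonium, which forms the new C–C bond and gives the β-iodoboronic ester 20; methoxide then adds to boron, and boron and iodide leave anti-periplanar. Because migration and elimination are both anti, the alkyl group ends up trans to the substituent that was cis to boron, so the E-boronate (B cis to CH3) should give only the Z-olefin. No ring is closed and no new stereocentre survives: the two sp3 centres of 20 (formed on either face) are destroyed again, and the existing centres are remote from the reacting atoms. The step needs iodination of the anionic boronate in preference to the 1,3-diene and the two isolated alkenes, which the far higher nucleophilicity of the boronate at −78 °C and the use of about one equivalent of iodine should secure, and it needs migration of carbon and not oxygen, which the pinacol ligand secures. The base-stable ortho ester and the absence of carbonyl groups in both partners keep the organolithium stage clean.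

Step 12
Reactants: 21 (4S)-2-ethoxy-2-ethyl-4-[(2Z,6S,7E,9E)-2,6,10-trimethyltrideca-2,7,9,12-tetraen-1-yl]-1,3-dioxolane
Product: 22 (2S,4Z,8S,9E,11E)-1-hydroxy-4,8,12-trimethylpentadeca-4,9,11,14-tetraen-2-yl propanoate
Conditions: AcOH/H2O/THF, 0 °C to rt
Reagents that add atoms: water, O
Why: Mild acid hydrolysis of the cyclic ortho ester through the dioxolan-2-ylium ion and its hemi-ortho ester, which should collapse kinetically with cleavage of the bond to the primary oxygen, so that the propanoyl group stays on the secondary hydroxyl; the stereocentre is untouched.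

Step 13
Reactants: 22 (2S,4Z,8S,9E,11E)-1-hydroxy-4,8,12-trimethylpentadeca-4,9,11,14-tetraen-2-yl propanoate
Product: 24 (2S,4Z,8S,9E,11E)-4,8,12-trimethyl-2-(propanoyloxy)pentadeca-4,9,11,14-tetraenoic acid, via aldehyde 23 (not isolated)
Conditions: TEMPO (20 mol %), PhI(OAc)2 (2.2 equiv), MeCN/H2O, 0 °C to rt
Reagents that add atoms: water, O
Why: Oxoammonium (TEMPO) oxidation of the primary alcohol through aldehyde 23 and its hydrate to the carboxylic acid under near-neutral conditions that should avoid acyl migration and leave the olefins and the α-stereocentre intact.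

Step 14
Reactants: 24 (2S,4Z,8S,9E,11E)-4,8,12-trimethyl-2-(propanoyloxy)pentadeca-4,9,11,14-tetraenoic acid
Product: 25 methyl (2S,4Z,8S,9E,11E)-4,8,12-trimethyl-2-(propanoyloxy)pentadeca-4,9,11,14-tetraenoate
Conditions: Me3SiCHN2, toluene/MeOH, 0 °C
Reagents that add atoms: (trimethylsilyl)diazomethane, C[Si](C)(C)C=[N+]=[N-]
Why: Methyl ester formation by diazoalkane O-alkylation of the carboxylic acid, without base and therefore without risk to the α-acyloxy stereocentre.

Step 15
Reactants: 25 methyl (2S,4Z,8S,9E,11E)-4,8,12-trimethyl-2-(propanoyloxy)pentadeca-4,9,11,14-tetraenoate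
Product: 26 (5S)-4-hydroxy-3-methyl-5-[(2Z,6S,7E,9E)-2,6,10-trimethyltrideca-2,7,9,12-tetraen-1-yl]furan-2(5H)-one
Conditions: LiN(SiMe3)2 (3 equiv), THF, −78 to 0 °C; then aq. HCl
Reagents that add atoms: none
Why: Dieckmann (intramolecular Claisen) condensation of an α-acyloxy ester: the propanoate α-carbon is deprotonated and acylated by the methyl ester in a 5-exo-trig closure of the furanone ring, driven by formation of the tetronate anion, which also shields C5–H so that the (5S) centre should be retained.

Step 16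
Reactants: 27 (2S)-2-methylbutan-1-amine; 28 2,5-dimethoxy-2,5-dihydrofuran
Product: 30 1-[(2S)-2-methylbutyl]-1,5-dihydro-2H-pyrrol-2-one, via Z-butenedial 29 (not isolated)
Conditions: 28, aq. HCl (pH 1), rt; then 27, rt; NaHCO3 work-up
Reagents that add atoms: none
Why: Acid hydrolysis of the bis-acetal to Z-butenedial 29, double condensation with the primary amine (5-exo closure of the hemiaminal nitrogen onto the second aldehyde) and tautomerisation to the conjugated lactam; the side-chain stereocentre is not involved.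

Step 17
Reactants: 30 1-[(2S)-2-methylbutyl]-1,5-dihydro-2H-pyrrol-2-one
Product: 32 3-bromo-1-[(2S)-2-methylbutyl]-1,5-dihydro-2H-pyrrol-2-one, via trans-dibromide 31 (not isolated)
Conditions: Br2, CH2Cl2, 0 °C; then Et3N, 0 °C to rt
Reagents that add atoms: bromine, BrBr
Why: Bromination–dehydrobromination of an α,β-unsaturated lactam: anti-addition of bromine gives dibromide 31, and loss of HBr through the acidic C3–H leaves bromine on the α-carbon.

Step 18
Reactants: 26 (5S)-4-hydroxy-3-methyl-5-[(2Z,6S,7E,9E)-2,6,10-trimethyltrideca-2,7,9,12-tetraen-1-yl]furan-2(5H)-one; 32 3-bromo-1-[(2S)-2-methylbutyl]-1,5-dihydro-2H-pyrrol-2-one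
Product: 34 (5S)-4-hydroxy-3-methyl-5-[(2Z,6S,7E,9E)-2,6,10-trimethyl-13-{1-[(2S)-2-methylbutyl]-2-oxo-2,5-dihydro-1H-pyrrol-3-yl}trideca-2,7,9-trien-1-yl]furan-2(5H)-one, via alkylborane 33 (not isolated)
Conditions: 26, 9-BBN (2.6 equiv), THF, 0 °C to rt; then 32, Pd(dppf)Cl2 (10 mol %), AsPh3, Cs2CO3, DMF/H2O, rt; aq. HCl work-up
Reagents that add atoms: none
Why: Hydroboration and B-alkyl Suzuki–Miyaura coupling: 9-BBN adds anti-Markovnikov to the only monosubstituted alkene (one equivalent is first consumed by the acidic enol O–H), and alkylborane 33 is coupled with the α-bromo lactam under aqueous base, which forms the last C–C bond without touching a stereocentre or an olefin geometry.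

## Compound list

1 | (4R)-4-benzyl-3-propanoyl-1,3-oxazolidin-2-one | CCC(=O)N1[C@H](Cc2ccccc2)COC1=O | starting material
2 | tert-butyl bromoacetate | BrCC(=O)OC(C)(C)C | starting material
3 | sodium (1Z)-1-[(4R)-4-benzyl-2-oxo-1,3-oxazolidin-3-yl]prop-1-en-1-olate (not isolated) | C/C=C(\[O-])N1[C@H](Cc2ccccc2)COC1=O.[Na+] | intermediate
4 | tert-butyl (3S)-4-[(4R)-4-benzyl-2-oxo-1,3-oxazolidin-3-yl]-3-methyl-4-oxobutanoate | CC(C)(C)OC(=O)C[C@H](C)C(=O)N1[C@H](Cc2ccccc2)COC1=O | intermediate
5 | tert-butyl (3S)-4-hydroxy-3-methylbutanoate | CC(C)(C)OC(=O)C[C@H](C)CO | intermediate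
6 | tert-butyl (3S)-3-methyl-4-oxobutanoate | CC(C)(C)OC(=O)C[C@H](C)C=O | intermediate
7 | tert-butyl (3S,4E)-5-iodo-3-methylpent-4-enoate | CC(C)(C)OC(=O)C[C@H](C)/C=C/I | intermediate
8 | pent-1-en-4-yne | C=CCC#C | starting material
9 | dimethyl[(1E)-2-methylpenta-1,4-dien-1-yl]alane (not isolated) | C=CC/C(C)=C/[Al](C)C | intermediate
10 | tert-butyl (3S,4E,6E)-3,7-dimethyldeca-4,6,9-trienoate | CC(C)(C)OC(=O)C[C@H](C)/C=C/C=C(\C)CC=C | intermediate
11 | (3S,4E,6E)-3,7-dimethyldeca-4,6,9-trien-1-ol | OCC[C@H](C)/C=C/C=C(\C)CC=C | intermediate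
12 | (4E,6E,8S)-10-iodo-4,8-dimethyldeca-1,4,6-triene | ICC[C@H](C)/C=C/C=C(\C)CC=C | intermediate
13 | (R)-glycidol, (2R)-oxiran-2-ylmethanol | OC[C@@H]1CO1 | starting material
14 | (2S)-pent-4-yne-1,2-diol | C#CC[C@@H](CO)O | intermediate
15 | triethyl orthopropanoate (1,1,1-triethoxypropane) | CCC(OCC)(OCC)OCC | starting material
16 | (4S)-2-ethoxy-2-ethyl-4-(prop-2-yn-1-yl)-1,3-dioxolane (C2 epimers) | CCOC1(CC)OC[C@H](CC#C)O1 | intermediate
17 | 2-{(1E)-3-[(4S)-2-ethoxy-2-ethyl-1,3-dioxolan-4-yl]-2-methylprop-1-en-1-yl}-4,4,5,5-tetramethyl-1,3,2-dioxaborolane | CCOC1(CC)OC[C@H](C/C(C)=C/B2OC(C)(C)C(C)(C)O2)O1 | intermediate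
18 | [(3S,4E,6E)-3,7-dimethyldeca-4,6,9-trien-1-yl]lithium (not isolated) | [Li]CC[C@H](C)/C=C/C=C(\C)CC=C | intermediate
19 | lithium [(3S,4E,6E)-3,7-dimethyldeca-4,6,9-trien-1-yl]{(1E)-3-[(4S)-2-ethoxy-2-ethyl-1,3-dioxolan-4-yl]-2-methylprop-1-en-1-yl}(pinacolato)borate (not isolated) | [Li+].C=CC/C(C)=C/C=C/[C@@H](C)CC[B-]1(/C=C(\C)C[C@H]2COC(CC)(OCC)O2)OC(C)(C)C(C)(C)O1 | intermediate
20 | β-iodoboronic ester, anti adduct with the alkyl group on the CH–B carbon and iodine on the C(CH3) carbon (not isolated; one of the two facial diastereomers shown, the other has both new centres inverted) | C=CC/C(C)=C/C=C/[C@@H](C)CC[C@@H](B1OC(C)(C)C(C)(C)O1)[C@](C)(I)C[C@H]1COC(CC)(OCC)O1 | intermediate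
21 | (4S)-2-ethoxy-2-ethyl-4-[(2Z,6S,7E,9E)-2,6,10-trimethyltrideca-2,7,9,12-tetraen-1-yl]-1,3-dioxolane | C=CC/C(C)=C/C=C/[C@@H](C)CC/C=C(/C)C[C@H]1COC(CC)(OCC)O1 | intermediate
22 | (2S,4Z,8S,9E,11E)-1-hydroxy-4,8,12-trimethylpentadeca-4,9,11,14-tetraen-2-yl propanoate | C=CC/C(C)=C/C=C/[C@@H](C)CC/C=C(/C)C[C@@H](CO)OC(=O)CC | intermediate
23 | (2S,4Z,8S,9E,11E)-4,8,12-trimethyl-1-oxopentadeca-4,9,11,14-tetraen-2-yl propanoate (not isolated) | C=CC/C(C)=C/C=C/[C@@H](C)CC/C=C(/C)C[C@@H](C=O)OC(=O)CC | intermediate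
24 | (2S,4Z,8S,9E,11E)-4,8,12-trimethyl-2-(propanoyloxy)pentadeca-4,9,11,14-tetraenoic acid | C=CC/C(C)=C/C=C/[C@@H](C)CC/C=C(/C)C[C@@H](C(=O)O)OC(=O)CC | intermediate
25 | methyl (2S,4Z,8S,9E,11E)-4,8,12-trimethyl-2-(propanoyloxy)pentadeca-4,9,11,14-tetraenoate | C=CC/C(C)=C/C=C/[C@@H](C)CC/C=C(/C)C[C@@H](C(=O)OC)OC(=O)CC | intermediate
26 | (5S)-4-hydroxy-3-methyl-5-[(2Z,6S,7E,9E)-2,6,10-trimethyltrideca-2,7,9,12-tetraen-1-yl]furan-2(5H)-one | C=CC/C(C)=C/C=C/[C@@H](C)CC/C=C(/C)C[C@@H]1OC(=O)C(C)=C1O | intermediate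
27 | (2S)-2-methylbutan-1-amine | CC[C@H](C)CN | starting material
28 | 2,5-dimethoxy-2,5-dihydrofuran | COC1C=CC(OC)O1 | starting material
29 | (2Z)-but-2-enedial (not isolated) | O=C/C=C\C=O | intermediate
30 | 1-[(2S)-2-methylbutyl]-1,5-dihydro-2H-pyrrol-2-one | CC[C@H](C)CN1CC=CC1=O | intermediate
31 | trans-3,4-dibromo-1-[(2S)-2-methylbutyl]pyrrolidin-2-one (not isolated; the 3S,4S isomer is shown, the 3R,4R isomer forms as well) | CC[C@H](C)CN1C[C@H](Br)[C@@H](Br)C1=O | intermediate
32 | 3-bromo-1-[(2S)-2-methylbutyl]-1,5-dihydro-2H-pyrrol-2-one | CC[C@H](C)CN1CC=C(Br)C1=O | intermediate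
33 | B-alkyl-9-borabicyclo[3.3.1]nonane from 26, enol oxygen also borylated (not isolated) | C(CC/C(C)=C/C=C/[C@@H](C)CC/C=C(/C)C[C@@H]1OC(=O)C(C)=C1OB1C2CCCC1CCC2)B1C2CCCC1CCC2 | intermediate
34 | (5S)-4-hydroxy-3-methyl-5-[(2Z,6S,7E,9E)-2,6,10-trimethyl-13-{1-[(2S)-2-methylbutyl]-2-oxo-2,5-dihydro-1H-pyrrol-3-yl}trideca-2,7,9-trien-1-yl]furan-2(5H)-one | CC[C@H](C)CN1CC=C(CCC/C(C)=C/C=C/[C@@H](C)CC/C=C(/C)C[C@@H]2OC(=O)C(C)=C2O)C1=O | target

## Step count and risks

Total step count: 18. Longest linear sequence: 13 steps (steps 1 to 7, 11 to 15 and 18).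

Steps most likely to fail:

Step 11 (key step). The iodine may be consumed by the conjugated diene, the boronate complex may form incompletely if the alkyllithium is quenched, or the ortho ester may be lost on exposure to iodine; each would lower conversion or the Z-selectivity. The fallback replaces the rearrangement by a B-alkyl Suzuki–Miyaura coupling with a Z-alkenyl iodide and sets out from diol 14 and iodide 12. Zirconium-catalysed syn-carboalumination of 14 (AlMe3, Cp2ZrCl2, 1,2-dichloroethane), then thermal chelation-controlled isomerisation and iodinolysis, should give (2S,4Z)-5-iodo-4-methylpent-4-ene-1,2-diol F1. Treatment with 15 and pyridinium p-toluenesulfonate gives (4S)-2-ethoxy-2-ethyl-4-[(2Z)-3-iodo-2-methylprop-2-en-1-yl]-1,3-dioxolane F2. Iodide 12 is converted with t-BuLi and then 9-methoxy-9-borabicyclo[3.3.1]nonane into lithium alkyl(methoxy)borate F3, which is coupled with F2 (Pd(dppf)Cl2, AsPh3, Cs2CO3, DMF/H2O) with retention of the olefin geometry. The fallback comes back to the route at 21.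

Step 18. The acidic enol may consume borane unproductively and the tetronate may slow transmetalation at palladium, or the aqueous base may move the skipped double bond into conjugation. The fallback moves the lactam coupling ahead of the formation of ring B and sets out from 21 and 32. Hydroboration of 21 with 9-BBN gives alkylborane F4, and coupling with 32 under the conditions of step 18 gives ortho ester lactam F5. Hydrolysis as in step 12 gives hydroxy propanoate F6, oxidation as in step 13 gives acid F7, and esterification as in step 14 gives methyl ester F8. A final Dieckmann condensation (LiN(SiMe3)2 or KOtBu, THF) closes ring B in the presence of the lactam. The fallback comes back to the route at 34.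

Step 12. The hemi-ortho ester may collapse unselectively, or the propanoyl group may migrate from the secondary to the primary oxygen. The fallback builds the same compound by ordinary protecting-group steps and sets out from 21. Full hydrolysis (aq. AcOH, then K2CO3, MeOH) gives (2S,4Z,8S,9E,11E)-4,8,12-trimethylpentadeca-4,9,11,14-tetraene-1,2-diol F9. Selective silylation of the primary hydroxyl (tert-butyldimethylsilyl chloride, imidazole) gives silyl ether F10. Acylation of the secondary hydroxyl (propanoic anhydride, 4-dimethylaminopyridine, pyridine) gives silyl ether propanoate F11, and HF·pyridine removes the silyl group. The fallback comes back to the route at 22.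

Further compounds
F1 | step 11 | (2S,4Z)-5-iodo-4-methylpent-4-ene-1,2-diol | I/C=C(/C)C[C@@H](CO)O
F2 | step 11 | (4S)-2-ethoxy-2-ethyl-4-[(2Z)-3-iodo-2-methylprop-2-en-1-yl]-1,3-dioxolane | CCOC1(CC)OC[C@H](C/C(C)=C\I)O1
F3 | step 11 | lithium [(3S,4E,6E)-3,7-dimethyldeca-4,6,9-trien-1-yl](methoxy)-9-borabicyclo[3.3.1]nonane borate | [Li+].C=CC/C(C)=C/C=C/[C@@H](C)CC[B-]1(OC)C2CCCC1CCC2
F4 | step 18 | B-alkyl-9-borabicyclo[3.3.1]nonane from 21 | C(CC/C(C)=C/C=C/[C@@H](C)CC/C=C(/C)C[C@H]1COC(CC)(OCC)O1)B1C2CCCC1CCC2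
F5 | step 18 | (4S)-2-ethoxy-2-ethyl-4-[(2Z,6S,7E,9E)-2,6,10-trimethyl-13-{1-[(2S)-2-methylbutyl]-2-oxo-2,5-dihydro-1H-pyrrol-3-yl}trideca-2,7,9-trien-1-yl]-1,3-dioxolane | CC[C@H](C)CN1CC=C(CCC/C(C)=C/C=C/[C@@H](C)CC/C=C(/C)C[C@H]2COC(CC)(OCC)O2)C1=O
F6 | step 18 | (2S,4Z,8S,9E,11E)-1-hydroxy-4,8,12-trimethyl-15-{1-[(2S)-2-methylbutyl]-2-oxo-2,5-dihydro-1H-pyrrol-3-yl}pentadeca-4,9,11-trien-2-yl propanoate | CC[C@H](C)CN1CC=C(CCC/C(C)=C/C=C/[C@@H](C)CC/C=C(/C)C[C@@H](CO)OC(=O)CC)C1=O
F7 | step 18 | (2S,4Z,8S,9E,11E)-4,8,12-trimethyl-15-{1-[(2S)-2-methylbutyl]-2-oxo-2,5-dihydro-1H-pyrrol-3-yl}-2-(propanoyloxy)pentadeca-4,9,11-trienoic acid | CC[C@H](C)CN1CC=C(CCC/C(C)=C/C=C/[C@@H](C)CC/C=C(/C)C[C@@H](C(=O)O)OC(=O)CC)C1=O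
F8 | step 18 | methyl (2S,4Z,8S,9E,11E)-4,8,12-trimethyl-15-{1-[(2S)-2-methylbutyl]-2-oxo-2,5-dihydro-1H-pyrrol-3-yl}-2-(propanoyloxy)pentadeca-4,9,11-trienoate | CC[C@H](C)CN1CC=C(CCC/C(C)=C/C=C/[C@@H](C)CC/C=C(/C)C[C@@H](C(=O)OC)OC(=O)CC)C1=O
F9 | step 12 | (2S,4Z,8S,9E,11E)-4,8,12-trimethylpentadeca-4,9,11,14-tetraene-1,2-diol | C=CC/C(C)=C/C=C/[C@@H](C)CC/C=C(/C)C[C@@H](CO)O
F10 | step 12 | (2S,4Z,8S,9E,11E)-1-{[tert-butyl(dimethyl)silyl]oxy}-4,8,12-trimethylpentadeca-4,9,11,14-tetraen-2-ol | C=CC/C(C)=C/C=C/[C@@H](C)CC/C=C(/C)C[C@@H](CO[Si](C)(C)C(C)(C)C)O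
F11 | step 12 | (2S,4Z,8S,9E,11E)-1-{[tert-butyl(dimethyl)silyl]oxy}-4,8,12-trimethylpentadeca-4,9,11,14-tetraen-2-yl propanoate | C=CC/C(C)=C/C=C/[C@@H](C)CC/C=C(/C)C[C@@H](CO[Si](C)(C)C(C)(C)C)OC(=O)CC
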